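**Retrosynthetic overview**
- Target ⇐ hydrolysis of its 20-phenylsulfanyl 19,20-lactone (an O,S-acetal of the lactol), carried as the 7-methoxymethyl ester.
- Key disconnection C10–C20: photoredox 6-exo radical cyclization of a C19 (phenylsulfanyl)methyl ester onto a 1(10)-alkene. The α-C19 tether sets the C10 quaternary centre.
- The 1(10)-ene 19-acid ⇐ reductive opening of the allylic 19,10-lactone of 13-deoxygibberellic acid.
- Rings A, B, C and D and the centres C3, C4, C5, C6, C8, C9 and C13 are bought in the starting gibberellin. The only ring made is the six-membered 19,20-lactone ring, in the key step.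

Assumption: 13-deoxygibberellic acid (the fermentation gibberellin numbered seven in the A series, sold pure and as a technical mixture with its 1,2-dihydro analogue) is taken as the commercial chiral starting material, and the target is written in the open 20-oxo 19-acid form of the given SMILES, which equilibrates with its 19,20-lactol.

Face convention: α is the ring A face that carries C19 (and C20 in the target). The 3-OH, H-5, H-9 and the C7 carboxyl lie on the β face.

**Step 1**
Reactants: 1 13-deoxygibberellic acid
Product: 2 13-deoxygibberellic acid 7-(methoxymethyl) ester
Conditions: MOMCl (1.1 equiv), Et3N (1.2 equiv), CH2Cl2, 0 °C, 1 h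
Reagents that add atoms: chloromethyl methyl ether, COCCl
Why: O-alkylation of the only free carboxylate (SN2 on the chloromethyl ether) is much faster than etherification of the hindered axial 3β-OH at 0 °C with one equivalent, and no stereocentre is touched.

**Step 2**
Reactants: 2 13-deoxygibberellic acid 7-(methoxymethyl) ester
Product: 3 3β-hydroxy-20-norgibberella-1(10),16-diene-7,19-dioic acid 7-(methoxymethyl) ester
Conditions: Pd(PPh3)4 (5 mol%), NaBH4 (2 equiv), THF, 0 → 20 °C, Ar; NaH2PO4 buffer (pH 5) work-up
Reagents that add atoms: none
Why: Tsuji–Trost ionization of the tertiary allylic lactone by zerovalent palladium gives a π-allylpalladium carboxylate that borohydride reduces at the less hindered secondary terminus C2 (palladium-catalysed allylic hydrogenolysis), which moves the alkene to C1=C10, frees the C19 acid and leaves C3, C4, C5 and C9 untouched.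

**Step 3**
Reactants: 3 3β-hydroxy-20-norgibberella-1(10),16-diene-7,19-dioic acid 7-(methoxymethyl) ester
Product: 4 7-(methoxymethyl) 19-[(phenylsulfanyl)methyl] 3β-hydroxy-20-norgibberella-1(10),16-diene-7,19-dioate
Conditions: ClCH2SPh (1.3 equiv), Cs2CO3 (1.1 equiv), NaI (10 mol%), DMF, 20 °C; neutral work-up (acid would relactonize C19 onto C10)
Reagents that add atoms: chloromethyl phenyl sulfide, ClCSc1ccccc1
Why: SN2 O-alkylation of the cesium C19 carboxylate by the reactive α-chloro sulfide gives the (phenylsulfanyl)methyl ester, the secondary alcohol is not alkylated under carbonate, and no stereocentre is involved.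

**Step 4**
Reactants: 4 7-(methoxymethyl) 19-[(phenylsulfanyl)methyl] 3β-hydroxy-20-norgibberella-1(10),16-diene-7,19-dioate
Product: 5 3β-hydroxy-20-(phenylsulfanyl)gibberell-16-ene-7,19-dioic acid 19,20-lactone 7-(methoxymethyl) ester (C20 on the α face of C10; mixture of C20 epimers)
Conditions: [Ir(dF(CF3)ppy)2(5,5'-d(CF3)bpy)]PF6 (2 mol%), 2,4,6-triisopropylbenzenethiol (20 mol%), 2,4,6-collidine (30 mol%), MeCN (0.02 M), 450 nm LEDs, 25–40 °C, Ar
Reagents that add atoms: none
Why: Proposed new method: the excited trivalent iridium complex (about +1.7 V) should oxidize only the aryl sulfide (about +1.6 V, the two alkenes lie above +1.9 V), collidine removes the CH2 proton acidified by both the sulfur radical cation and the acyloxy group, and the resulting α-thio-α-acyloxy radical, held by the axial α-C19 carboxyl directly over C10, closes 6-exo onto the 1(10)-alkene through a chair-like bicyclo[3.3.1] transition state (attack at C1 would need a boat-bridged bicyclo[3.2.2] ring), which forms the C10–C20 bond and sets the C10 quaternary centre with C20 on the α face by tether control, after which the secondary C1 radical takes hydrogen from the thiol and the thiyl radical is reduced by divalent iridium to close both cycles, while premature hydrogen transfer to the uncyclized radical only regenerates 4; the closest known reaction types are photoredox α-C–H alkylation of thioethers with Michael acceptors through radical-cation deprotonation and thiol-cocatalysed photoredox hydrofunctionalization of alkenes, neither of which has been shown for an acyloxymethyl sulfide, an unactivated trisubstituted alkene or quaternary-centre formation.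

**Step 5**
Reactants: 5 3β-hydroxy-20-(phenylsulfanyl)gibberell-16-ene-7,19-dioic acid 19,20-lactone 7-(methoxymethyl) ester
Product: 7 target gibberellin (3β-hydroxy-20-oxogibberell-16-ene-7,19-dioic acid), via target lactol methoxymethyl ester 6 (not isolated)
Conditions: AgNO3 (2.5 equiv), acetone–H2O 4:1, 40 °C; filter; then 0.5 M HCl, THF–H2O, 20 °C, 2 h
Reagents that add atoms: water, O
Why: The α-acyloxy sulfide ionizes under the acid formed in situ to a thionium ion (Pummerer-type), water adds and monovalent silver removes benzenethiolate irreversibly to give the lactol, and dilute acid then hydrolyses the acetal-type methoxymethyl ester, while the quaternary C10 cannot epimerize and the lactol opens to the 20-oxo 19-acid form of the target.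

**Compound list**
1 | 13-deoxygibberellic acid (3β-hydroxy-20-norgibberella-1,16-diene-7,19-dioic acid 19,10-lactone, lactone bridge on the α face) | C=C1C[C@]23C[C@H]1CC[C@H]2[C@]14C=C[C@H](O)[C@@](C)(C(=O)O4)[C@H]1[C@@H]3C(=O)O | starting material
2 | 13-deoxygibberellic acid 7-(methoxymethyl) ester | C=C1C[C@]23C[C@H]1CC[C@H]2[C@]14C=C[C@H](O)[C@@](C)(C(=O)O4)[C@H]1[C@@H]3C(=O)OCOC | intermediate
3 | 3β-hydroxy-20-norgibberella-1(10),16-diene-7,19-dioic acid 7-(methoxymethyl) ester (free 19-acid) | C=C1C[C@]23C[C@H]1CC[C@H]2C1=CC[C@H](O)[C@@](C)(C(=O)O)[C@H]1[C@@H]3C(=O)OCOC | intermediate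
4 | 7-(methoxymethyl) 19-[(phenylsulfanyl)methyl] 3β-hydroxy-20-norgibberella-1(10),16-diene-7,19-dioate | C=C1C[C@]23C[C@H]1CC[C@H]2C1=CC[C@H](O)[C@@](C)(C(=O)OCSc2ccccc2)[C@H]1[C@@H]3C(=O)OCOC | intermediate
5 | 3β-hydroxy-20-(phenylsulfanyl)gibberell-16-ene-7,19-dioic acid 19,20-lactone 7-(methoxymethyl) ester (C20 α on C10; C20 epimers) | C=C1C[C@]23C[C@H]1CC[C@H]2[C@]14CC[C@H](O)[C@@](C)(C(=O)OC4Sc2ccccc2)[C@H]1[C@@H]3C(=O)OCOC | intermediate
6 | target lactol methoxymethyl ester (3β,20-dihydroxygibberell-16-ene-7,19-dioic acid 19,20-lactone 7-(methoxymethyl) ester; not isolated) | C=C1C[C@]23C[C@H]1CC[C@H]2[C@]14CC[C@H](O)[C@@](C)(C(=O)OC4O)[C@H]1[C@@H]3C(=O)OCOC | intermediate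
7 | target gibberellin (3β-hydroxy-20-oxogibberell-16-ene-7,19-dioic acid, open 20-oxo 19-acid form) | C=C1C[C@]23C[C@H]1CC[C@H]2[C@]1(C=O)CC[C@H](O)[C@@](C)(C(=O)O)[C@H]1[C@@H]3C(=O)O | target

**Totals**
Total step count: 5. Longest linear sequence: 5 steps, from 1.

**Three steps most likely to fail**

Step 4 (the proposed new step). The sulfide radical cation may not be deprotonated productively, the α-thio radical may be over-oxidized, or the photoredox cycle may stall before the slow ring closure. The fallback uses known chemistry and sets out from 4. N-Chlorosuccinimide in CH2Cl2 at 0 °C chlorinates the sulfide α-carbon (classical α-chlorination of sulfides) to give the 19-[chloro(phenylsulfanyl)methyl] ester F1. Slow addition of Bu3SnH with AIBN in benzene at 80 °C then generates the same tethered radical by chlorine abstraction (stannane chain cyclization of α-chloro sulfides). The higher temperature helps the ester rotamer needed for closure, and the 6-exo cyclization returns to the route at 5. This fallback changes how the radical is made (neutral chain, no radical cation, no thiol) but still relies on the same 6-exo closure onto C10, so it does not help if that closure itself is unfavourable.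

Step 2. Hydride may be delivered to C10 instead of C2 (giving the 10-H 1,2-ene), or the π-allyl intermediate may eliminate to dienes. The fallback sets out from 1 and changes both mechanism and order. Lithium in liquid NH3/THF with t-BuOH at −78 °C (NH4Cl quench) cleaves the allylic lactone of the unprotected acid by electron transfer. The allyl anion is expected to protonate at the less substituted C2, and this gives 3β-hydroxy-20-norgibberella-1(10),16-diene-7,19-dioic acid F2. One equivalent of MOMCl with Et3N at −40 °C then esterifies the more acidic, less hindered C7 carboxyl in preference to the axial C19 carboxyl on the quaternary C4. This selectivity is likely only moderate and would need chromatographic separation. The fallback comes back to the route at 3.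

Step 5. Silver-assisted hydrolysis at the hindered C20 may be slow, and longer acid exposure endangers the 16-methylene. The fallback sets out from 5 and uses acyl cleavage instead of sulfur activation. LiOH in THF–H2O at 0 °C attacks the activated C19 lactone carbonyl, the released hemithioacetal alkoxide collapses to the C20 aldehyde and benzenethiolate, and the methoxymethyl ester is saponified in the same operation. Careful acidification to pH 3 gives 7 directly. The low temperature is intended to suppress C3 epimerization by retro-aldol, which remains a risk while C19 is still in the lactone. This fallback makes no new compound (F0).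

**Further compounds**
F1 | step 4 | 7-(methoxymethyl) 19-[chloro(phenylsulfanyl)methyl] 3β-hydroxy-20-norgibberella-1(10),16-diene-7,19-dioate | C=C1C[C@]23C[C@H]1CC[C@H]2C1=CC[C@H](O)[C@@](C)(C(=O)OC(Cl)Sc2ccccc2)[C@H]1[C@@H]3C(=O)OCOC
F2 | step 2 | 3β-hydroxy-20-norgibberella-1(10),16-diene-7,19-dioic acid | C=C1C[C@]23C[C@H]1CC[C@H]2C1=CC[C@H](O)[C@@](C)(C(=O)O)[C@H]1[C@@H]3C(=O)O
F0 | step 5 | none | none
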